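**Retrosynthetic overview**
- The target comes from O-demethylation of its (S)-6-methoxy-2H-chromene.
- The benzene ring and the pyran ring are made together: Dötz benzannulation of (CO)5Cr=C(OMe)CH=CH2 with an enantiopure (R)-propargylic trityl ether, then o-quinone methide formation and oxa-6π closure on the Cr(CO)3-bound arene. The carbinol centre relays its chirality to C2 and is itself lost.
- The propargylic ether comes from asymmetric alkynylation of a (2E,6E)-C20 enal, which comes from formylolefination of a C18 methyl ketone.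
- The C18 ketone comes from Negishi carboalumination of a C13 alkyne and 1,4-addition to methyl vinyl ketone; the alkyne comes from dihydro-β-ionone.
- Ring order: the trimethylcyclohexene ring is bought; the benzene and pyran rings form in step 7.

Assumption: the sense of the chirality relay in step 7 is taken from the anti-alkoxy model (carbinol H eclipsing the ring C–O bond, OCPh3 anti to Cr(CO)3, ring closure anti to Cr). If the sense proved opposite, the antipodal ligand would be used in step 4.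

**Step 1**
Reactants: 1 4-(2,6,6-trimethylcyclohex-1-en-1-yl)butan-2-one (dihydro-β-ionone)
Product: 3 2-(but-3-yn-1-yl)-1,3,3-trimethylcyclohex-1-ene, via enol diethyl phosphate 2 (not isolated)
Conditions: LiN(iPr)2 (1.1 equiv), THF, −78 °C; ClP(O)(OEt)2, −78 °C → rt; then LiN(iPr)2 (2.3 equiv), −78 °C → rt; H2O
Reagents that add atoms: none
Why: Negishi one-pot methyl ketone → terminal alkyne conversion, in which the kinetic CH3 enolate is O-phosphorylated and the enol phosphate undergoes base-induced elimination.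

**Step 2**
Reactants: 3 2-(but-3-yn-1-yl)-1,3,3-trimethylcyclohex-1-ene; 4 but-3-en-2-one (methyl vinyl ketone)
Product: 6 (5E)-6-methyl-8-(2,6,6-trimethylcyclohex-1-en-1-yl)oct-5-en-2-one, via (E)-alkenyldimethylalane 5 (not isolated)
Conditions: Me3Al (2 equiv), Cp2ZrCl2 (0.25 equiv), CH2Cl2, rt; then THF, CuBr·SMe2 (0.1 equiv), 4, −20 → 0 °C; aq NH4Cl
Reagents that add atoms: trimethylaluminium, C[Al](C)C
Why: Negishi Zr-catalysed syn-carboalumination fixes the (E) trisubstituted alkene, and the alkenyl group is then passed to copper and added 1,4 to the enone with retention of geometry (organocopper conjugate addition).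

**Step 3**
Reactants: 6 (5E)-6-methyl-8-(2,6,6-trimethylcyclohex-1-en-1-yl)oct-5-en-2-one; 7 diethyl [(E)-2-(cyclohexylamino)ethenyl]phosphonate
Product: 9 (2E,6E)-3,7-dimethyl-9-(2,6,6-trimethylcyclohex-1-en-1-yl)nona-2,6-dienal, via N-cyclohexyl 1-azadiene 8 (not isolated)
Conditions: NaH, THF, 0 °C → reflux; then aq oxalic acid/hexane, rt; (2E) isomer separated on silica (E:Z about 3:1)
Reagents that add atoms: water, O
Why: Nagata formylolefination (Horner–Wadsworth–Emmons reaction of a phosphonate metalloenamine) followed by imine hydrolysis gives the enal, and the (2E) geometry that step 7 depends on is secured by removing the (2Z) isomer.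

**Step 4**
Reactants: 9 (2E,6E)-3,7-dimethyl-9-(2,6,6-trimethylcyclohex-1-en-1-yl)nona-2,6-dienal; 10 ethynyl(trimethyl)silane
Product: 12 (3R,4E,8E)-5,9-dimethyl-11-(2,6,6-trimethylcyclohex-1-en-1-yl)undeca-4,8-dien-1-yn-3-ol, via C-trimethylsilyl alkynol 11 (not isolated)
Conditions: Me2Zn (3 equiv), ProPhenol ligand (20 mol%, antipode giving the 3R carbinol), Ph3PO (40 mol%), toluene, 4 °C; aq NH4Cl; then K2CO3, MeOH, rt
Reagents that add atoms: none
Why: Trost dinuclear-zinc (ProPhenol) asymmetric alkynylation of an α,β-unsaturated aldehyde delivers the alkynylzinc to one aldehyde face and sets C3 as R, and methanolysis then removes the C-silyl group.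

**Step 5**
Reactants: 12 (3R,4E,8E)-5,9-dimethyl-11-(2,6,6-trimethylcyclohex-1-en-1-yl)undeca-4,8-dien-1-yn-3-ol
Product: 13 {[(3R,4E,8E)-5,9-dimethyl-11-(2,6,6-trimethylcyclohex-1-en-1-yl)undeca-4,8-dien-1-yn-3-yl]oxy}triphenylmethane
Conditions: Ph3CCl (1.5 equiv), DBU (2 equiv), CH2Cl2, rt
Reagents that add atoms: trityl chloride, ClC(c1ccccc1)(c1ccccc1)c1ccccc1
Why: O-tritylation (trityl cation captured by the carbinol oxygen) leaves the C3–O bond intact, so the R centre is retained, and the bulky ether is chosen because facial induction in benzannulation rises with the size of the propargylic ether.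

**Step 6**
Reactants: 14 hexacarbonylchromium Cr(CO)6; 15 ethenylmagnesium bromide CH2=CHMgBr
Product: 17 pentacarbonyl(1-methoxyprop-2-en-1-ylidene)chromium (CO)5Cr=C(OMe)CH=CH2, via bromomagnesium acylchromate 16 (not isolated)
Conditions: THF, −78 → 0 °C; then Me3OBF4, CH2Cl2/H2O, 0 °C; kept cold and dark, used at once
Reagents that add atoms: trimethyloxonium tetrafluoroborate, C[O+](C)C.F[B-](F)(F)F
Why: Fischer carbene synthesis, in which the vinyl Grignard adds to a CO ligand and the acylchromate is O-methylated by the Meerwein salt.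

**Step 7**
Reactants: 13 {[(3R,4E,8E)-5,9-dimethyl-11-(2,6,6-trimethylcyclohex-1-en-1-yl)undeca-4,8-dien-1-yn-3-yl]oxy}triphenylmethane; 17 pentacarbonyl(1-methoxyprop-2-en-1-ylidene)chromium
Product: 20 (2S)-6-methoxy-2-methyl-2-[(3E)-4-methyl-6-(2,6,6-trimethylcyclohex-1-en-1-yl)hex-3-en-1-yl]-2H-chromene, via planar-chiral phenol Cr(CO)3 complex 18 (not isolated), via o-quinone methide Cr(CO)3 complex 19 (not isolated)
Conditions: THF (0.05 M in 13), 17 (1.5 equiv, added over 2 h), 50 °C, 14 h, Ar, dark; then air, rt, filtration through silica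
Reagents that add atoms: none
Why: Proposed new method: a Dötz benzannulation (alkyne insertion into the alkenylcarbene, CO insertion, 6π closure of the dienylketene, tautomerisation) builds the benzene ring as the Cr(CO)3-bound 4-methoxyphenol 18 with the side chain ortho to the new OH, the bulky (R)-trityloxy centre steering Cr(CO)3 to one arene face, then loss of Ph3COH gives the still metal-bound o-quinone methide 19, whose oxa-6π electrocyclisation closes the pyran ring from the face remote from Cr(CO)3, so that this facial bias together with the fixed (E) geometry of the trisubstituted alkene terminus sets C2 as S while the carbinol centre is erased; the closest known reaction types are the benzannulation/o-quinone methide/electrocyclisation cascade of alkenyl Fischer carbenes with alkenyl propargyl ethers (both chromene rings in one step, racemic) and the central-to-planar-to-central chirality relay of chromium-bound o-quinone methides in the analogous benzannulation/hetero-Diels–Alder cascade.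

**Step 8**
Reactants: 20 (2S)-6-methoxy-2-methyl-2-[(3E)-4-methyl-6-(2,6,6-trimethylcyclohex-1-en-1-yl)hex-3-en-1-yl]-2H-chromene
Product: 21 (2S)-2-methyl-2-[(3E)-4-methyl-6-(2,6,6-trimethylcyclohex-1-en-1-yl)hex-3-en-1-yl]-2H-chromen-6-ol
Conditions: LiPPh2 (from Ph2PH and n-BuLi, 3 equiv), THF, 25 °C; aq NH4Cl
Reagents that add atoms: none
Why: SN2 O-demethylation of the aryl methyl ether by diphenylphosphide under basic conditions at room temperature, which touch neither the C2–O bond nor the unactivated alkenes, so the S centre is not scrambled.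

**Compound list**
1 | 4-(2,6,6-trimethylcyclohex-1-en-1-yl)butan-2-one (dihydro-β-ionone) | CC(=O)CCC1=C(C)CCCC1(C)C | starting material
2 | diethyl 4-(2,6,6-trimethylcyclohex-1-en-1-yl)but-1-en-2-yl phosphate | C=C(CCC1=C(C)CCCC1(C)C)OP(=O)(OCC)OCC | intermediate
3 | 2-(but-3-yn-1-yl)-1,3,3-trimethylcyclohex-1-ene | C#CCCC1=C(C)CCCC1(C)C | intermediate
4 | but-3-en-2-one | CC(=O)C=C | starting material
5 | dimethyl[(1E)-2-methyl-4-(2,6,6-trimethylcyclohex-1-en-1-yl)but-1-en-1-yl]alane | C[Al](C)/C=C(\C)CCC1=C(C)CCCC1(C)C | intermediate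
6 | (5E)-6-methyl-8-(2,6,6-trimethylcyclohex-1-en-1-yl)oct-5-en-2-one | CC(=O)CC/C=C(\C)CCC1=C(C)CCCC1(C)C | intermediate
7 | diethyl [(E)-2-(cyclohexylamino)ethenyl]phosphonate | CCOP(=O)(/C=C/NC1CCCCC1)OCC | starting material
8 | (2E,6E)-N-cyclohexyl-3,7-dimethyl-9-(2,6,6-trimethylcyclohex-1-en-1-yl)nona-2,6-dien-1-imine | C(=NC1CCCCC1)/C=C(\C)CC/C=C(\C)CCC1=C(C)CCCC1(C)C | intermediate
9 | (2E,6E)-3,7-dimethyl-9-(2,6,6-trimethylcyclohex-1-en-1-yl)nona-2,6-dienal | O=C/C=C(\C)CC/C=C(\C)CCC1=C(C)CCCC1(C)C | intermediate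
10 | ethynyl(trimethyl)silane | C#C[Si](C)(C)C | starting material
11 | (3R,4E,8E)-5,9-dimethyl-1-(trimethylsilyl)-11-(2,6,6-trimethylcyclohex-1-en-1-yl)undeca-4,8-dien-1-yn-3-ol | C[Si](C)(C)C#C[C@H](O)/C=C(\C)CC/C=C(\C)CCC1=C(C)CCCC1(C)C | intermediate
12 | (3R,4E,8E)-5,9-dimethyl-11-(2,6,6-trimethylcyclohex-1-en-1-yl)undeca-4,8-dien-1-yn-3-ol | C#C[C@H](O)/C=C(\C)CC/C=C(\C)CCC1=C(C)CCCC1(C)C | intermediate
13 | {[(3R,4E,8E)-5,9-dimethyl-11-(2,6,6-trimethylcyclohex-1-en-1-yl)undeca-4,8-dien-1-yn-3-yl]oxy}triphenylmethane | C#C[C@H](OC(c1ccccc1)(c1ccccc1)c1ccccc1)/C=C(\C)CC/C=C(\C)CCC1=C(C)CCCC1(C)C | intermediate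
14 | hexacarbonylchromium | O=C=[Cr](=C=O)(=C=O)(=C=O)(=C=O)=C=O | starting material
15 | ethenylmagnesium bromide | C=C[Mg]Br | starting material
16 | bromomagnesium pentacarbonyl(prop-2-enoyl)chromate | C=CC([O-])=[Cr](=C=O)(=C=O)(=C=O)(=C=O)=C=O.[Mg+]Br | intermediate
17 | pentacarbonyl(1-methoxyprop-2-en-1-ylidene)chromium | COC(C=C)=[Cr](=C=O)(=C=O)(=C=O)(=C=O)=C=O | intermediate
18 | tricarbonyl{η6-2-[(1R,2E,6E)-3,7-dimethyl-1-(triphenylmethoxy)-9-(2,6,6-trimethylcyclohex-1-en-1-yl)nona-2,6-dien-1-yl]-4-methoxyphenol}chromium (η6 bonding and planar chirality not encoded) | COc1ccc(O)c(c1)[C@H](OC(c1ccccc1)(c1ccccc1)c1ccccc1)/C=C(\C)CC/C=C(\C)CCC1=C(C)CCCC1(C)C.O=C=[Cr](=C=O)=C=O | intermediate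
19 | tricarbonylchromium complex of 6-[(2E,6E)-3,7-dimethyl-9-(2,6,6-trimethylcyclohex-1-en-1-yl)nona-2,6-dien-1-ylidene]-4-methoxycyclohexa-2,4-dien-1-one | COC1=CC(=C/C=C(\C)CC/C=C(\C)CCC2=C(C)CCCC2(C)C)C(=O)C=C1.O=C=[Cr](=C=O)=C=O | intermediate
20 | (2S)-6-methoxy-2-methyl-2-[(3E)-4-methyl-6-(2,6,6-trimethylcyclohex-1-en-1-yl)hex-3-en-1-yl]-2H-chromene | CC1=C(CC/C(C)=C/CC[C@@]2(C)C=Cc3cc(OC)ccc3O2)C(C)(C)CCC1 | intermediate
21 | (2S)-2-methyl-2-[(3E)-4-methyl-6-(2,6,6-trimethylcyclohex-1-en-1-yl)hex-3-en-1-yl]-2H-chromen-6-ol | CC1=C(CC/C(C)=C/CC[C@@]2(C)C=Cc3cc(O)ccc3O2)C(C)(C)CCC1 | target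

**Step count**
Total steps: 8. Longest linear sequence: 7 (steps 1, 2, 3, 4, 5, 7, 8); step 6 is a one-step side branch.

**Steps most likely to fail, with fallbacks**

Step 7 is the main risk: the benzannulation yield and the fidelity of the chromium-mediated chirality relay are both uncertain. The fallback sets out from enal 9 and returns at 20, with the stereocentre set by a palladium catalyst instead. Enal 9 is reduced (NaBH4, CeCl3·7H2O, MeOH, 0 °C) to (2E,6E)-3,7-dimethyl-9-(2,6,6-trimethylcyclohex-1-en-1-yl)nona-2,6-dien-1-ol F1, which is converted (ClCO2Me, pyridine) into methyl (2E,6E)-3,7-dimethyl-9-(2,6,6-trimethylcyclohex-1-en-1-yl)nona-2,6-dien-1-yl carbonate F2. A Tsuji–Trost asymmetric O-allylation of commercial 2-hydroxy-5-methoxybenzaldehyde (Pd2(dba)3·CHCl3, Trost diaminocyclohexane bisphosphine ligand, CH2Cl2, rt) attacks the more substituted allyl terminus and gives 2-{[(3S,6E)-3,7-dimethyl-9-(2,6,6-trimethylcyclohex-1-en-1-yl)nona-1,6-dien-3-yl]oxy}-5-methoxybenzaldehyde F3. Wittig methylenation (Ph3P=CH2, THF) gives 1-{[(3S,6E)-3,7-dimethyl-9-(2,6,6-trimethylcyclohex-1-en-1-yl)nona-1,6-dien-3-yl]oxy}-2-ethenyl-4-methoxybenzene F4. Ring-closing metathesis with first-generation Grubbs catalyst RuCl2(PCy3)2(=CHPh) (CH2Cl2, rt) closes the pyran ring to 20 without touching the C–O bond.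

Step 6 is risky because the parent vinyl carbene complex polymerises easily. The fallback sets out from 14 and returns at 18, using a silicon-bearing surrogate. (E)-Me3SiCH=CHLi (from the commercial bromide and t-BuLi, Et2O, −78 °C) adds to 14 to give lithium pentacarbonyl[(2E)-3-(trimethylsilyl)prop-2-enoyl]chromate F5. Me3OBF4 converts it into the bench-stable pentacarbonyl[(2E)-1-methoxy-3-(trimethylsilyl)prop-2-en-1-ylidene]chromium F6. Its benzannulation with 13 (THF, 50 °C) ends with a 1,3-shift of silicon from carbon to oxygen, giving the tricarbonylchromium complex of {2-[(1R,2E,6E)-3,7-dimethyl-1-(triphenylmethoxy)-9-(2,6,6-trimethylcyclohex-1-en-1-yl)nona-2,6-dien-1-yl]-4-methoxyphenoxy}trimethylsilane F7. Bu4NF (THF, −40 °C → rt) then frees the phenoxide of 18, from which 19 and 20 follow as in step 7.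

Step 2 is risky in the aluminium-to-copper transfer and the 1,4-addition to a polymerisable enone. The fallback sets out from 3 and returns at 6, replacing the conjugate addition by a cross-coupling. The alkenylalane 5 is quenched with I2 to give 2-[(3E)-4-iodo-3-methylbut-3-en-1-yl]-1,3,3-trimethylcyclohex-1-ene F8. Commercial 2-methyl-2-vinyl-1,3-dioxolane is hydroborated with 9-BBN (THF, rt) to give 9-[2-(2-methyl-1,3-dioxolan-2-yl)ethyl]-9-borabicyclo[3.3.1]nonane F9. B-alkyl Suzuki–Miyaura coupling of F8 with F9 (PdCl2(dppf), Cs2CO3, DMF/THF/H2O, rt) gives 2-methyl-2-[(3E)-4-methyl-6-(2,6,6-trimethylcyclohex-1-en-1-yl)hex-3-en-1-yl]-1,3-dioxolane F10, and mild hydrolysis (pyridinium p-toluenesulfonate, aqueous acetone) gives 6.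

**Further compounds**
F1 | step 7 | (2E,6E)-3,7-dimethyl-9-(2,6,6-trimethylcyclohex-1-en-1-yl)nona-2,6-dien-1-ol | OC/C=C(\C)CC/C=C(\C)CCC1=C(C)CCCC1(C)C
F2 | step 7 | methyl (2E,6E)-3,7-dimethyl-9-(2,6,6-trimethylcyclohex-1-en-1-yl)nona-2,6-dien-1-yl carbonate | COC(=O)OC/C=C(\C)CC/C=C(\C)CCC1=C(C)CCCC1(C)C
F3 | step 7 | 2-{[(3S,6E)-3,7-dimethyl-9-(2,6,6-trimethylcyclohex-1-en-1-yl)nona-1,6-dien-3-yl]oxy}-5-methoxybenzaldehyde | COc1ccc(O[C@](C)(C=C)CC/C=C(\C)CCC2=C(C)CCCC2(C)C)c(C=O)c1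
F4 | step 7 | 1-{[(3S,6E)-3,7-dimethyl-9-(2,6,6-trimethylcyclohex-1-en-1-yl)nona-1,6-dien-3-yl]oxy}-2-ethenyl-4-methoxybenzene | COc1ccc(O[C@](C)(C=C)CC/C=C(\C)CCC2=C(C)CCCC2(C)C)c(C=C)c1
F5 | step 6 | lithium pentacarbonyl[(2E)-3-(trimethylsilyl)prop-2-enoyl]chromate | C[Si](C)(C)/C=C/C([O-])=[Cr](=C=O)(=C=O)(=C=O)(=C=O)=C=O.[Li+]
F6 | step 6 | pentacarbonyl[(2E)-1-methoxy-3-(trimethylsilyl)prop-2-en-1-ylidene]chromium | COC(/C=C/[Si](C)(C)C)=[Cr](=C=O)(=C=O)(=C=O)(=C=O)=C=O
F7 | step 6 | tricarbonylchromium complex of {2-[(1R,2E,6E)-3,7-dimethyl-1-(triphenylmethoxy)-9-(2,6,6-trimethylcyclohex-1-en-1-yl)nona-2,6-dien-1-yl]-4-methoxyphenoxy}trimethylsilane | COc1ccc(O[Si](C)(C)C)c(c1)[C@H](OC(c1ccccc1)(c1ccccc1)c1ccccc1)/C=C(\C)CC/C=C(\C)CCC1=C(C)CCCC1(C)C.O=C=[Cr](=C=O)=C=O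
F8 | step 2 | 2-[(3E)-4-iodo-3-methylbut-3-en-1-yl]-1,3,3-trimethylcyclohex-1-ene | I/C=C(\C)CCC1=C(C)CCCC1(C)C
F9 | step 2 | 9-[2-(2-methyl-1,3-dioxolan-2-yl)ethyl]-9-borabicyclo[3.3.1]nonane | CC1(CCB2C3CCCC2CCC3)OCCO1
F10 | step 2 | 2-methyl-2-[(3E)-4-methyl-6-(2,6,6-trimethylcyclohex-1-en-1-yl)hex-3-en-1-yl]-1,3-dioxolane | CC1(CC/C=C(\C)CCC2=C(C)CCCC2(C)C)OCCO1
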